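**Retrosynthetic overview**
1. Target 22 ⇒ 3-ketone 20 (C3 O-malonylation with Meldrum's acid, preceded by axial-selective ketone reduction); the C15 ester is already in place.
2. Key disconnection C3–C4 (ring A): 20 ⇒ monocyclic nitrile 18. A tertiary C4 radical, made by hydrogen-atom addition to an isopropenyl group on C5, closes ring A onto the nitrile carbon C3 of the C10 arm.
3. Enabling feature: in ring A the quaternary C4 (two methyls, C18/C19) is bonded to the oxygen-bearing C3, and the C5–C4 and C10–C1 bonds leave ring B trans to each other. C4 is therefore a masked isopropenyl group, C3 a nitrile carbon, and ring B (C5–C10, C7=C8, methyl on C8) is the ring of carvone.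
4. 18 ⇒ (S)-carvone: C10 quaternary centre by two enolate alkylations (methyl, then allyl = C1–C3); C9 side chain by Grignard 1,2-addition and formate hydrogenolysis; C13–C16 by alkyne carboalumination/formaldehyde; then esterification and allyl → aldehyde → nitrile.
5. Ring order: ring B comes intact from the chiral pool; ring A is the only ring formed, in the key step.

Key step: step 9

Assumption: (S)-3-methylpentanoic acid is taken as a catalogue compound; labdane numbering (C1–C20) is used for all intermediates, and the target is (3S,5S,9R,10S), i.e. an ent-labdane with an axial C3 oxygen trans to the C10 methyl.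

**Step 1**
Reactants: 1 (S)-(+)-carvone
Product: 3 trans-6-methylcarvone, via carvone lithium dienolate 2 (not isolated)
Conditions: LiN(i-Pr)2, THF, −78 °C; then MeI, −78 → 0 °C
Reagents that add atoms: iodomethane, CI
Why: Kinetic α′-deprotonation (C10) gives the cross-conjugated dienolate, whose alkylation with iodomethane (enolate alkylation) should occur anti to the neighbouring isopropenyl group; the C10 configuration is provisional because step 2 re-enolises this centre.

**Step 2**
Reactants: 3 trans-6-methylcarvone
Product: 5 6-allyl-6-methylcarvone, via lithium enolate 4 (not isolated)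
Conditions: LiN(i-Pr)2, THF, DMPU, −78 °C; then allyl bromide, −78 → 0 °C
Reagents that add atoms: allyl bromide, C=CCBr
Why: Enolate alkylation of the tetrasubstituted enolate on the face anti to the C5 isopropenyl group should set the C10 quaternary centre with the allyl arm (C1–C3) trans and the methyl cis to isopropenyl, which is the trans relationship of the two future ring A arms.

**Step 3**
Reactants: 5 6-allyl-6-methylcarvone; 6 4-bromo-1-(trimethylsilyl)but-1-yne
Product: 9 C9 tertiary allylic methyl carbonate, via Grignard reagent 7 (not isolated), via bromomagnesium alkoxide 8 (not isolated)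
Conditions: 6, Mg, THF, rt; then 5, LaCl3·2LiCl (0.3 equiv), THF, 0 °C; then ClCO2Me, 0 °C → rt
Reagents that add atoms: methyl chloroformate, COC(=O)Cl
Why: LaCl3·2LiCl-promoted Grignard 1,2-addition should occur on the carbonyl face opposite the pseudo-axial C10 methyl (syn to H-5), fixing the C9 carbinol configuration, and the hindered tertiary alkoxide is trapped in situ as its carbonate (O-acylation).

**Step 4**
Reactants: 9 C9 tertiary allylic methyl carbonate
Product: 11 terminal alkyne, via silyl alkyne 10 (not isolated)
Conditions: Pd2(dba)3·CHCl3 (2.5 mol %), n-Bu3P (5 mol %), HCO2H, Et3N, THF, 40 °C; then MeOH, K2CO3 (cat.), rt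
Reagents that add atoms: none
Why: Formate hydrogenolysis of an allylic carbonate (Tsuji-type reductive allylic substitution): zerovalent palladium ionises the carbonate with inversion, the (allyl)Pd(O2CH) intermediate is σ-bound at the less hindered C7 and delivers hydride to the more substituted terminus C9 on the metal-bearing face, so H-9 should enter anti to the departed oxygen (side chain equatorial, cis to the C10 methyl) with the double bond kept at C7=C8, after which K2CO3/MeOH removes the alkynyl silyl group.

**Step 5**
Reactants: 11 terminal alkyne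
Product: 14 3,4-seco-ent-labda-2,4(18),7,13E-tetraen-15-ol, via alkenylalane 12 (not isolated), via lithium alanate 13 (not isolated)
Conditions: AlMe3, Cp2ZrCl2 (0.25 equiv), CH2Cl2, 0 °C → rt; then n-BuLi, THF, −78 °C; then (CH2O)n, −78 °C → rt; aq. HCl work-up
Reagents that add atoms: trimethylaluminium, C[Al](C)C; formaldehyde (as paraformaldehyde), C=O
Why: Cp2ZrCl2-catalysed syn-methylalumination of the terminal alkyne (Negishi carboalumination) places methyl on C13 and aluminium on C14 cis to each other, and hydroxymethylation of the alanate proceeds with retention, so the 13E alkene is fixed; the isolated alkenes should not carbometalate under these conditions.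

**Step 6**
Reactants: 14 3,4-seco-ent-labda-2,4(18),7,13E-tetraen-15-ol; 15 (S)-3-methylpentanoic acid
Product: 16 3,4-seco-ent-labda-2,4(18),7,13E-tetraen-15-yl (S)-3-methylpentanoate
Conditions: DCC, DMAP (cat.), CH2Cl2, 0 °C → rt
Reagents that add atoms: none
Why: Steglich esterification of an unhindered primary allylic alcohol; the β-stereocentre of the acid cannot epimerise.

**Step 7**
Reactants: 16 3,4-seco-ent-labda-2,4(18),7,13E-tetraen-15-yl (S)-3-methylpentanoate
Product: 17 3-oxo-3,4-seco-ent-labda-4(18),7,13E-trien-15-yl (S)-3-methylpentanoate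
Conditions: PdCl2(PhCN)2 (10 mol %), CuCl2·2H2O (10 mol %), AgNO2 (5 mol %), t-BuOH–MeNO2, O2 (1 atm), rt
Reagents that add atoms: dioxygen, O=O
Why: Nitrite-modified aldehyde-selective Wacker oxidation: only the monosubstituted alkene should be oxidised by divalent palladium, at its terminal carbon (reinforced by the adjacent quaternary C10), while the 1,1-disubstituted and trisubstituted alkenes and the ester are inert.

**Step 8**
Reactants: 17 3-oxo-3,4-seco-ent-labda-4(18),7,13E-trien-15-yl (S)-3-methylpentanoate
Product: 18 3-nitrile of the 3,4-seco-ent-labda-4(18),7,13E-trien-15-yl (S)-3-methylpentanoate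
Conditions: Ph2P(O)ONH2, toluene, 85 °C
Reagents that add atoms: O-(diphenylphosphinyl)hydroxylamine, NOP(=O)(c1ccccc1)c1ccccc1
Why: Condensation to the O-phosphinyl oxime and thermal loss of diphenylphosphinic acid (one-pot aldoxime dehydration) should give the nitrile under neutral conditions that spare ester and alkenes.

**Step 9**
Reactants: 18 3-nitrile of the 3,4-seco-ent-labda-4(18),7,13E-trien-15-yl (S)-3-methylpentanoate
Product: 20 3-oxo-ent-labda-7,13E-dien-15-yl (S)-3-methylpentanoate, via ketimine 19 (not isolated)
Conditions: Fe(acac)3 (0.3 equiv), PhSiH3 (2.5 equiv), EtOH, 60 °C; then 1 M HCl, THF, rt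
Reagents that add atoms: water, O
Why: The Fe–H species formed from Fe(acac)3 and PhSiH3 transfers a hydrogen atom to the CH2 terminus of the isopropenyl group, which creates the second C4 methyl and the tertiary C4 radical; this adds to the nitrile carbon C3, the iminyl radical is reduced to ketimine 19, and acid hydrolysis gives the C3 ketone. The closest known reaction type is the MHAT reductive cyclisation of alkenyl nitriles to cyclic ketones bearing α-quaternary centres, catalysed by Fe(acac)3 with PhSiH3. Ring A is closed in the 6-exo-dig mode (C4 radical onto C3≡N; ring atoms C4–C5–C10–C1–C2–C3). No stereocentre is created (C4 carries two methyls, C3 is trigonal); the trans ring fusion follows from the trans, diequatorial C5 and C10 arms set in step 2, and C3 is left to step 10. The step needs hydrogen-atom transfer to the 1,1-disubstituted alkene rather than the two trisubstituted ones, and a radical lifetime long enough for the slow nitrile addition: the first is secured by the higher reactivity of the terminal alkene and a limited silane charge, the second by the absence of a fast hydrogen donor under MHAT conditions and by the radical and nitrile sitting on adjacent ring carbons.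

**Step 10**
Reactants: 20 3-oxo-ent-labda-7,13E-dien-15-yl (S)-3-methylpentanoate
Product: 21 (3S)-3-hydroxy-ent-labda-7,13E-dien-15-yl (S)-3-methylpentanoate (axial hydroxyl)
Conditions: LiBH(s-Bu)3 (1.2 equiv), THF, −78 °C; then H2O
Reagents that add atoms: none
Why: Hindered trialkylborohydride reduction: the reagent avoids the axial trajectory flanked by the axial hydrogens on C1 and C5 and should deliver hydride equatorially, setting C3 with the hydroxyl axial and trans to the C10 methyl, as is general for 4,4-dimethyl-3-ketones of decalins, while the ester survives at −78 °C.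

**Step 11**
Reactants: 21 (3S)-3-hydroxy-ent-labda-7,13E-dien-15-yl (S)-3-methylpentanoate
Product: 22 target, 3-[(3S,5S,9R,10S)-15-((S)-3-methylpentanoyloxy)-ent-labda-7,13E-dien-3-yloxy]-3-oxopropanoic acid
Conditions: Meldrum's acid (2 equiv), toluene, 100 °C
Reagents that add atoms: Meldrum's acid (2,2-dimethyl-1,3-dioxane-4,6-dione), CC1(C)OC(=O)CC(=O)O1
Why: Thermal alcoholysis of Meldrum's acid (acylation with loss of acetone) should give the malonic half-ester directly, without a protecting group, and with retention at C3.

**Compound list**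
1 | (S)-(+)-carvone | CC1=CC[C@@H](CC1=O)C(C)=C | starting material
2 | carvone lithium dienolate (C9–C10 enolate) | CC1=CC[C@H](C(C)=C)C=C1O[Li] | intermediate (not isolated)
3 | trans-6-methylcarvone (methyl trans to isopropenyl, major epimer) | O=C1C(C)=CC[C@H](C(C)=C)[C@H]1C | intermediate
4 | lithium enolate of 3 | CC1=CC[C@H](C(C)=C)C(C)=C1O[Li] | intermediate (not isolated)
5 | 6-allyl-6-methylcarvone (allyl trans, methyl cis to isopropenyl) | O=C1C(C)=CC[C@H](C(C)=C)[C@@]1(C)CC=C | intermediate
6 | 4-bromo-1-(trimethylsilyl)but-1-yne | C[Si](C)(C)C#CCCBr | starting material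
7 | [4-(trimethylsilyl)but-3-yn-1-yl]magnesium bromide | C[Si](C)(C)C#CCC[Mg]Br | intermediate (not isolated)
8 | bromomagnesium alkoxide of the C9 carbinol | C[Si](C)(C)C#CCC[C@@]1(O[Mg]Br)C(C)=CC[C@H](C(C)=C)[C@@]1(C)CC=C | intermediate (not isolated)
9 | C9 tertiary allylic methyl carbonate (side chain syn to H-5, carbonate cis to C10 methyl) | C[Si](C)(C)C#CCC[C@@]1(OC(=O)OC)C(C)=CC[C@H](C(C)=C)[C@@]1(C)CC=C | intermediate
10 | silyl alkyne (H-9 syn to H-5, side chain cis to C10 methyl, C7=C8) | C[Si](C)(C)C#CCC[C@@H]1C(C)=CC[C@H](C(C)=C)[C@@]1(C)CC=C | intermediate (not isolated)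
11 | terminal alkyne (C13≡C14) | C#CCC[C@@H]1C(C)=CC[C@H](C(C)=C)[C@@]1(C)CC=C | intermediate
12 | (E)-alkenyldimethylalane | C[Al](C)/C=C(\C)CC[C@@H]1C(C)=CC[C@H](C(C)=C)[C@@]1(C)CC=C | intermediate (not isolated)
13 | lithium (E)-alkenyl(butyl)dimethylalanate | [Li+].CCCC[Al-](C)(C)/C=C(\C)CC[C@@H]1C(C)=CC[C@H](C(C)=C)[C@@]1(C)CC=C | intermediate (not isolated)
14 | 3,4-seco-ent-labda-2,4(18),7,13E-tetraen-15-ol | OC/C=C(\C)CC[C@@H]1C(C)=CC[C@H](C(C)=C)[C@@]1(C)CC=C | intermediate
15 | (S)-3-methylpentanoic acid | CC[C@H](C)CC(=O)O | starting material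
16 | 3,4-seco-ent-labda-2,4(18),7,13E-tetraen-15-yl (S)-3-methylpentanoate | CC[C@H](C)CC(=O)OC/C=C(\C)CC[C@@H]1C(C)=CC[C@H](C(C)=C)[C@@]1(C)CC=C | intermediate
17 | 3-oxo-3,4-seco-ent-labda-4(18),7,13E-trien-15-yl (S)-3-methylpentanoate (aldehyde) | CC[C@H](C)CC(=O)OC/C=C(\C)CC[C@@H]1C(C)=CC[C@H](C(C)=C)[C@@]1(C)CCC=O | intermediate
18 | corresponding 3-nitrile | CC[C@H](C)CC(=O)OC/C=C(\C)CC[C@@H]1C(C)=CC[C@H](C(C)=C)[C@@]1(C)CCC#N | intermediate
19 | 3-imino-ent-labda-7,13E-dien-15-yl (S)-3-methylpentanoate | CC[C@H](C)CC(=O)OC/C=C(\C)CC[C@@H]1C(C)=CC[C@@H]2C(C)(C)C(=N)CC[C@@]12C | intermediate (not isolated)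
20 | 3-oxo-ent-labda-7,13E-dien-15-yl (S)-3-methylpentanoate | CC[C@H](C)CC(=O)OC/C=C(\C)CC[C@@H]1C(C)=CC[C@@H]2C(C)(C)C(=O)CC[C@@]12C | intermediate
21 | (3S)-3-hydroxy-ent-labda-7,13E-dien-15-yl (S)-3-methylpentanoate (axial OH) | CC[C@H](C)CC(=O)OC/C=C(\C)CC[C@@H]1C(C)=CC[C@@H]2C(C)(C)[C@@H](O)CC[C@@]12C | intermediate
22 | CNP0234792.1 | CC[C@H](C)CC(=O)OC/C=C(\C)CC[C@@H]1C(C)=CC[C@@H]2C(C)(C)[C@@H](OC(=O)CC(=O)O)CC[C@@]12C | target

**Step count:** 11 steps in total; longest linear sequence 11 steps (from (S)-carvone).

**Steps most likely to fail**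
1. Step 9 (key step). The tertiary C4 radical may be reduced, or may shift a hydrogen from C2, faster than it adds to the nitrile; hydrogen-atom transfer may also take place at the trisubstituted alkenes. Fallback: setting out from aldehyde 17, the same radical (Fe(acac)3, PhSiH3, EtOH, 60 °C) is trapped by the much faster 6-exo-trig addition to the aldehyde carbonyl, with the alkoxyl radical reduced by divalent iron. This should give the C3 carbinol epimer mixture F1, which Dess–Martin periodinane oxidises to ketone 20, where the route is rejoined.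
2. Step 4. Hydride may be delivered to the less substituted terminus C7, which would move the double bond to C8=C9; the allylpalladium intermediate may instead lose a β-hydrogen to give dienes; or ionisation of the hindered carbonate may be slow. Fallback: setting out from enone 5, nucleophilic epoxidation (H2O2, NaOH, MeOH) anti to the isopropenyl group gives the epoxy ketone F2. Wharton transposition (N2H4·H2O, AcOH, MeOH) gives the transposed allylic alcohol F3 (C7 hydroxyl, C8=C9), which is esterified to the picolinate F4 (picolinic acid, DCC, DMAP). Anti-SN2′ substitution with Grignard reagent 7 and CuBr·SMe2 (THF, −40 °C) then places the side chain on C9 anti to the leaving group and returns the alkene to C7=C8, giving silyl alkyne 10, which is desilylated to 11 as in step 4.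
3. Step 7. Alkene isomerisation or Markovnikov oxidation to the methyl ketone may compete. Fallback: setting out from 16, hydroboration with disiamylborane (selective for the monosubstituted alkene) and NaBO3·4H2O oxidation give the primary alcohol F5, and Dess–Martin periodinane oxidation returns aldehyde 17.

**Further compounds**
F1 | step 9 | 3-hydroxy-ent-labda-7,13E-dien-15-yl (S)-3-methylpentanoate, C3 epimer mixture | CC[C@H](C)CC(=O)OC/C=C(\C)CC[C@@H]1C(C)=CC[C@@H]2C(C)(C)C(O)CC[C@@]12C
F2 | step 4 | 7,8-epoxy ketone of 5 (epoxide anti to isopropenyl) | O=C1[C@@]2(C)O[C@H]2C[C@H](C(C)=C)[C@@]1(C)CC=C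
F3 | step 4 | transposed allylic alcohol (C7 hydroxyl anti to isopropenyl, C8=C9) | CC1=C[C@](C)(CC=C)[C@@H](C(C)=C)C[C@@H]1O
F4 | step 4 | picolinate of F3 | CC1=C[C@](C)(CC=C)[C@@H](C(C)=C)C[C@@H]1OC(=O)c2ccccn2
F5 | step 7 | 3-hydroxy-3,4-seco-ent-labda-4(18),7,13E-trien-15-yl (S)-3-methylpentanoate | CC[C@H](C)CC(=O)OC/C=C(\C)CC[C@@H]1C(C)=CC[C@H](C(C)=C)[C@@]1(C)CCCO
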